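**The split.** Set the clock aside and ask how the open intermediate divides between its two exits, target and side product, in these flasks.

| setting | Monday's | Tuesday's | eta | gamma |
|---|---|---|---|---|
| substrate | 2.6 M | 2.6 M | 2.6 M | 2.6 M |
| reagent | 0.40 equiv | 0.60 equiv | 0.800 equiv | 0.800 equiv |
| free catalyst | 0.15 mol% | 0.15 mol% | 0.15 mol% | 0.15 mol% |
| second catalyst | 10 mol% | 10 mol% | 10 mol% | 10 mol% |
| temperature | 105 °C | 118 °C | 110 °C | 125 °C |
| remark | run made earlier | run made earlier |  |  |
| time |  |  | 5.0 min | 5.0 min |

| run | time / min | target / % | substrate / % |
|---|---|---|---|
| Monday's | 1.33 | 28.3 | 17.3 |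
| Monday's | 2.50 | 34.6 | 11.8 |
| Monday's | 4.00 | 34.9 | 8.9 |
| Monday's | 5.00 | 38.0 | 5.5 |
| Tuesday's | 0.667 | 31.4 | 16.0 |
| Tuesday's | 2.00 | 42.5 | 4.0 |
| Tuesday's | 3.00 | 44.3 | 3.3 |
| Tuesday's | 5.00 | 44.6 | 0.1 |

(scatter of a reading: 1 percentage point)

- the best flask by amount of target, in percent of the substrate charged; "all alike" if 1.5 percentage points covers them all (eta / gamma / all alike)
- amount of target at the end, in percent of the substrate charged, eta
- amount of target at the end, in percent of the substrate charged, gamma

**The constant.** Capture and loss each run in proportion to c(open intermediate), so it cancels from their ratio. I assume that, at fixed c(second catalyst), capture also scales with c(reagent). Summed over a run, side product made is then the logarithm of reagent charged over reagent left, divided by a constant. Tuesday's last reading, counting the unaccounted 55.3% as side product, gives 2.46. This is the split constant, target made per side product made for each equivalent of free reagent, a selectivity factor. Monday's last reading gives 5.30, larger than Tuesday's. It is a soft reading, since 38.0% of target stands close to 0.40 equiv of reagent with a scatter of 1 percentage point. Interpolating the logarithm in temperature between the two runs gives 3.95 for eta at 110 °C. Gamma at 125 °C lies above Tuesday's 118 °C, so its 1.63 is an extrapolation from the same two readings, soft Monday's among them.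

**The bracket.** Target equals the reagent charge times one minus the exponential of minus the constant times side product, and I take side product as what target leaves of the substrate. Side product set at the full charge gives an upper bound. Putting that target back gives too little side product, hence a lower bound, and the bounds then close in turn. For eta they run 78.5%, 45.8%, 70.6%, 55.0%, 66.5%, 58.7%. For gamma they run 64.3%, 35.3%, 52.1%, 43.3%, 48.2%, 45.6%. I commit to eta as the better flask, its lower bound standing above gamma's upper one.

**The check.** The forecast names eta, with 54% for eta, under my bracket, and 49% for gamma, over mine, on the ground that “heat favours the loss”. The flasks give 61.2% for eta and 46.6% for gamma, so eta holds more target, and each value lies inside my bracket.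

    substrate + free catalyst ⇌ free catalyst + open intermediate (K = 2.00, k = 86.0 /M/s, Ea = 40.0 kJ/mol, ΔH = −4.00 kJ/mol)
    second catalyst + open intermediate ⇌ catalyst intermediate (K = 0.00780 /M, k = 0.260 /M/s, Ea = 59.0 kJ/mol, ΔH = −14.0 kJ/mol)
    reagent + catalyst intermediate → second catalyst + target (k = 7.80 /M/s, Ea = 53.0 kJ/mol)
    open intermediate → side product (k = 0.00810 /s, Ea = 115 kJ/mol)
    (constants at 110 °C)

**The neighbour.** A neighbour of gamma is charged with 25 mol% of second catalyst instead of 10 mol%. I scale gamma's split constant with that charge, which gives 4.07. Starting from gamma's 46.6% of target, the rounds run 70.9%, 55.5%, 66.9%, 59.2%, 64.8%, 60.9%. That neighbour ends with 36.5% of side product and 63.5% of target.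

The runs were generated by integration with made-up constants, and the scatter is random.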